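The pyranone ring is opened at O1–C8a and C4–C4a. Those bonds end on C8a and C4a, adjacent carbons of ring A that are each flanked by an oxygen-bearing carbon (C8 and C5); ring A can therefore enter as the symmetric 3,6-bis(methoxymethoxy)benzyne, for which no regiochemical question arises. In a single operation the alkoxide oxygen of an (R)-β-hydroxy ester adds to the aryne and the aryl anion so formed acylates itself on the ester, closing the chromanone around an untouched C2 stereocentre. The two precursors are an ortho-silylaryl triflate and the O-trimethylsilyl ether of methyl (3R,15Z)-3-hydroxyicos-15-enoate, the alcohol coming from ketoreductase reduction of the β-keto ester.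

Key step: step 7

Assumption: 2-bromobenzene-1,4-diol and (13Z)-octadec-13-enoic acid are taken as purchasable, and the target stereocentre is read from the SMILES as 2R.

Step 1
Reactants: 1 2-bromobenzene-1,4-diol (bromohydroquinone)
Product: 2 2-bromo-1,4-bis(methoxymethoxy)benzene
Conditions: NaH, MOMCl, DMF, 0 °C to rt
Reagents that add atoms: chloromethyl methyl ether (MOMCl), COCCl
Why: Williamson-type O-alkylation of both phenoxides by the reactive α-chloro ether should be fast and complete, and the aryl bromide is inert to NaH at this temperature.

Step 2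
Reactants: 2 2-bromo-1,4-bis(methoxymethoxy)benzene
Product: 5 2-bromo-3,6-bis(methoxymethoxy)phenol, via lithiated bromide 3 (not isolated), via lithium arylborate 4 (not isolated)
Conditions: B(OiPr)3, LiN(iPr)2, THF, −78 °C; then H2O2, aq NaOH, 0 °C
Reagents that add atoms: hydrogen peroxide, OO
Why: The ring proton between bromine and an acetal oxygen is the most acidic, so directed ortho-lithiation by the amide base should occur there, the borate already present captures the aryllithium before it can lose LiBr, and alkaline peroxide oxidation of the aryl–boron bond then gives the phenol.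

Step 3
Reactants: 5 2-bromo-3,6-bis(methoxymethoxy)phenol
Product: 9 3,6-bis(methoxymethoxy)-2-(trimethylsilyl)phenyl trifluoromethanesulfonate, via aryl silyl ether 6 (not isolated), via ortho-lithiated silyl ether 7 (not isolated), via lithium silylphenolate 8 (not isolated)
Conditions: (Me3Si)2NH, THF, 65 °C, evaporate; n-BuLi, THF, −78 °C; PhNTf2, −78 °C to rt; aq NH4Cl
Reagents that add atoms: hexamethyldisilazane, C[Si](C)(C)N[Si](C)(C)C; N-phenylbis(trifluoromethanesulfonimide), O=S(=O)(N(c1ccccc1)S(=O)(=O)C(F)(F)F)C(F)(F)F
Why: O-silylation, bromine–lithium exchange and anionic 1,3-silyl migration from oxygen to carbon (retro-Brook rearrangement) should place the trimethylsilyl group on the former C–Br carbon, and the phenoxide so released is triflated by the mild N-aryl triflimide, which spares the acetals.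

Step 4
Reactants: 10 (13Z)-octadec-13-enoic acid; 11 potassium methyl malonate
Product: 14 methyl (15Z)-3-oxoicos-15-enoate, via acyl imidazolide 12 (not isolated), via acylmalonate half ester 13 (not isolated)
Conditions: 1,1'-carbonyldiimidazole, THF, rt; then 11, MgCl2, THF, rt to 50 °C; 1 M HCl
Reagents that add atoms: none
Why: In this Masamune–Brooks homologation the acyl imidazolide C-acylates the magnesium enolate of the malonate half ester and the adduct decarboxylates on acidification, under conditions that leave the Z-alkene alone.

Step 5
Reactants: 14 methyl (15Z)-3-oxoicos-15-enoate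
Product: 15 methyl (3R,15Z)-3-hydroxyicos-15-enoate
Conditions: R-selective ketoreductase, NADP+ (cat.), iPrOH, phosphate buffer pH 7, 30 °C
Reagents that add atoms: none
Why: Enzymatic asymmetric ketone reduction with a ketoreductase picked from a commercial panel should deliver hydride to the face that gives the R alcohol (enzyme control of C3), with the cofactor recycled by propan-2-ol and neither the ester nor the alkene accepted as a substrate.

Step 6
Reactants: 15 methyl (3R,15Z)-3-hydroxyicos-15-enoate
Product: 16 methyl (3R,15Z)-3-[(trimethylsilyl)oxy]icos-15-enoate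
Conditions: (Me3Si)2NH, Me3SiCl (cat.), CH2Cl2, rt; evaporate
Reagents that add atoms: hexamethyldisilazane, C[Si](C)(C)N[Si](C)(C)C
Why: Silylation of the secondary alcohol by the disilazane gives only ammonia as by-product, so the moisture-sensitive ether can be used after evaporation, and the stereocentre is not involved.

Step 7
Reactants: 16 methyl (3R,15Z)-3-[(trimethylsilyl)oxy]icos-15-enoate; 9 3,6-bis(methoxymethoxy)-2-(trimethylsilyl)phenyl trifluoromethanesulfonate
Product: 20 (2R)-2-[(12Z)-heptadec-12-en-1-yl]-5,8-bis(methoxymethoxy)-2,3-dihydro-4H-chromen-4-one, via 3,6-bis(methoxymethoxy)benzyne 17 (not isolated), via caesium alkoxide 18 (not isolated), via aryl anion 19 (not isolated)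
Conditions: CsF, 18-crown-6 (cat.), THF, 40 °C, 9 added slowly
Reagents that add atoms: none
Why: Proposed new method: fluoride removes the silyl group of 9 to release the symmetric aryne 17 and opens the Si–O bond of 16 to the caesium alkoxide 18, which adds to either of the two equivalent aryne carbons (bond O1–C8a) and leaves the aryl anion 19 on the neighbouring carbon, next to an acetal oxygen that stabilises it inductively and holds the caesium ion. Anion 19 attacks the ester carbonyl in a 6-exo-trig closure (bond C4–C4a) and the tetrahedral intermediate expels methoxide, which takes the silyl group from another molecule of 16 and thereby regenerates 18, so that fluoride only has to start the chain. The closest known reaction types are the fluoride-promoted annulation of arynes with salicylate esters to xanthones, the insertion of arynes into the O–H bond of aliphatic alcohols and the Parham cyclisation of ortho-lithiated aryl ethers onto a tethered ester to give chroman-4-ones. No stereocentre is created: C2 comes from 15, its C–O bond is never broken, and the R configuration is therefore carried through. Regiochemistry is settled by the symmetry of 17; what the step needs is acylation of 19 ahead of its protonation, which is secured by masking the hydroxyl as its silyl ether (no O–H in the flask), by an ether solvent free of acidic C–H bonds and by the six-membered transition state. Because methoxide ends as MeOSiMe3 the medium stays close to neutral, which protects 20 from racemisation by retro-oxa-Michael ring opening.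

Step 8
Reactants: 20 (2R)-2-[(12Z)-heptadec-12-en-1-yl]-5,8-bis(methoxymethoxy)-2,3-dihydro-4H-chromen-4-one
Product: 21 (2R)-2-[(12Z)-heptadec-12-en-1-yl]-5,8-dihydroxy-2,3-dihydro-4H-chromen-4-one
Conditions: HCl (1.25 M in MeOH), rt, argon
Reagents that add atoms: none
Why: Acid-catalysed acetal exchange with methanol should remove both phenolic methoxymethyl ethers at room temperature, where the isolated Z-alkene, the ketone and the C2 stereocentre are stable, and oxygen is excluded because the product is a hydroquinone.

Compound list
1 | 2-bromobenzene-1,4-diol (bromohydroquinone) | Oc1ccc(O)c(Br)c1 | starting material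
2 | 2-bromo-1,4-bis(methoxymethoxy)benzene | COCOc1ccc(OCOC)c(Br)c1 | intermediate
3 | [2-bromo-3,6-bis(methoxymethoxy)phenyl]lithium | [Li]c1c(Br)c(OCOC)ccc1OCOC | intermediate
4 | lithium [2-bromo-3,6-bis(methoxymethoxy)phenyl]tri(propan-2-yloxy)borate | [Li+].CC(C)O[B-](OC(C)C)(OC(C)C)c1c(Br)c(OCOC)ccc1OCOC | intermediate
5 | 2-bromo-3,6-bis(methoxymethoxy)phenol | Oc1c(Br)c(OCOC)ccc1OCOC | intermediate
6 | [2-bromo-3,6-bis(methoxymethoxy)phenoxy]trimethylsilane | C[Si](C)(C)Oc1c(Br)c(OCOC)ccc1OCOC | intermediate
7 | {3,6-bis(methoxymethoxy)-2-[(trimethylsilyl)oxy]phenyl}lithium | [Li]c1c(O[Si](C)(C)C)c(OCOC)ccc1OCOC | intermediate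
8 | lithium 3,6-bis(methoxymethoxy)-2-(trimethylsilyl)phenolate | [Li+].[O-]c1c([Si](C)(C)C)c(OCOC)ccc1OCOC | intermediate
9 | 3,6-bis(methoxymethoxy)-2-(trimethylsilyl)phenyl trifluoromethanesulfonate | COCOc1ccc(OCOC)c(OS(=O)(=O)C(F)(F)F)c1[Si](C)(C)C | intermediate
10 | (13Z)-octadec-13-enoic acid | CCCC/C=C\CCCCCCCCCCCC(=O)O | starting material
11 | potassium methyl malonate (potassium 3-methoxy-3-oxopropanoate) | COC(=O)CC(=O)[O-].[K+] | starting material
12 | (13Z)-1-(1H-imidazol-1-yl)octadec-13-en-1-one | CCCC/C=C\CCCCCCCCCCCC(=O)n1ccnc1 | intermediate
13 | (15Z)-2-(methoxycarbonyl)-3-oxoicos-15-enoic acid, present in the flask as its magnesium salt | CCCC/C=C\CCCCCCCCCCCC(=O)C(C(=O)O)C(=O)OC | intermediate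
14 | methyl (15Z)-3-oxoicos-15-enoate | CCCC/C=C\CCCCCCCCCCCC(=O)CC(=O)OC | intermediate
15 | methyl (3R,15Z)-3-hydroxyicos-15-enoate | CCCC/C=C\CCCCCCCCCCC[C@@H](O)CC(=O)OC | intermediate
16 | methyl (3R,15Z)-3-[(trimethylsilyl)oxy]icos-15-enoate | CCCC/C=C\CCCCCCCCCCC[C@@H](O[Si](C)(C)C)CC(=O)OC | intermediate
17 | 3,6-bis(methoxymethoxy)benzyne (1,4-bis(methoxymethoxy)-2,3-didehydrobenzene) | COCOC1=CC=C(OCOC)C#C1 | intermediate
18 | caesium (3R,15Z)-1-methoxy-1-oxoicos-15-en-3-olate | CCCC/C=C\CCCCCCCCCCC[C@@H]([O-])CC(=O)OC.[Cs+] | intermediate
19 | caesium 2-{[(3R,15Z)-1-methoxy-1-oxoicos-15-en-3-yl]oxy}-3,6-bis(methoxymethoxy)benzen-1-ide | CCCC/C=C\CCCCCCCCCCC[C@@H](Oc1[c-]c(OCOC)ccc1OCOC)CC(=O)OC.[Cs+] | intermediate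
20 | (2R)-2-[(12Z)-heptadec-12-en-1-yl]-5,8-bis(methoxymethoxy)-2,3-dihydro-4H-chromen-4-one | CCCC/C=C\CCCCCCCCCCC[C@@H]1CC(=O)c2c(OCOC)ccc(OCOC)c2O1 | intermediate
21 | (2R)-2-[(12Z)-heptadec-12-en-1-yl]-5,8-dihydroxy-2,3-dihydro-4H-chromen-4-one (CNP0081592.1) | CCCC/C=C\CCCCCCCCCCC[C@@H]1CC(=O)c2c(O)ccc(O)c2O1 | target

Total step count: 8.
Longest linear sequence: 5 steps (steps 4, 5, 6, 7 and 8; the aryne arm, steps 1, 2, 3, 7 and 8, is equally long).

Steps most likely to fail

Step 7. The aryl anion may be protonated (by traces of water, by the solvent or by the α-methylene of the ester) before it acylates, which would stop the sequence at the open aryl ether. The basic chain carriers may also cause β-elimination in the silyloxy ester, or erode the enantiopurity of the product by reversible ring opening. The fallback uses known chemistry only; it sets out from the free alcohol 15 and the aryne precursor 9 and comes back to the route at 20. Fluoride-induced insertion of the aryne into the O–H bond of the alcohol (KF, 18-crown-6, THF, −20 °C to rt), an established O-arylation of aliphatic alcohols that leaves the carbinol C–O bond intact, should give methyl (3R,15Z)-3-[2,5-bis(methoxymethoxy)phenoxy]icos-15-enoate F1. This is also the compound expected if step 7 stops at the protonation stage, so such material can be fed into the same sequence. Saponification (LiOH, THF/H2O, 0 °C) should give (3R,15Z)-3-[2,5-bis(methoxymethoxy)phenoxy]icos-15-enoic acid F2. Trifluoroacetic anhydride (CH2Cl2, 0 °C) converts it into the mixed anhydride (3R,15Z)-3-[2,5-bis(methoxymethoxy)phenoxy]icos-15-enoic trifluoroacetic anhydride F3. F3 should close by intramolecular Friedel–Crafts acylation at the only free position ortho to the ether oxygen, the classical route from 3-aryloxy acids to chroman-4-ones, to give 20. Any methoxymethyl ether lost to the acid released is of no consequence, because step 8 removes both.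

Step 5. The long lipophilic keto ester may be turned over too slowly, or with insufficient facial selectivity, by the enzymes available. The fallback sets out from 14 and comes back at 15 by homogeneous Noyori asymmetric hydrogenation (RuCl2[(R)-BINAP] (cat.), H2 at about 4 atm, MeOH, 50 °C). The R ligand is known to give (R)-3-hydroxy esters from 3-oxo esters, and the low pressure is chosen because the chelating keto ester is reduced far faster than an isolated internal alkene. This fallback makes no new compound (entry F0).

Step 2. The hindered borate may capture the lithiated bromide too slowly, so that loss of LiBr or halogen migration intervenes, or the crowded aryl–boron bond may resist oxidation. The fallback sets out from 2 and comes back at 5. Deprotonation with LiN(iPr)2 (THF, −78 °C) followed by the small, fast electrophile DMF should give 2-bromo-3,6-bis(methoxymethoxy)benzaldehyde F4. Baeyer–Villiger oxidation (mCPBA, NaHCO3, CH2Cl2, rt), in which the electron-rich aryl group migrates, should give 2-bromo-3,6-bis(methoxymethoxy)phenyl formate F5. Methanolysis of the formate (K2CO3, MeOH, rt) then gives 5.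

Further compounds
F1 | step 7 | methyl (3R,15Z)-3-[2,5-bis(methoxymethoxy)phenoxy]icos-15-enoate | CCCC/C=C\CCCCCCCCCCC[C@@H](Oc1cc(OCOC)ccc1OCOC)CC(=O)OC
F2 | step 7 | (3R,15Z)-3-[2,5-bis(methoxymethoxy)phenoxy]icos-15-enoic acid | CCCC/C=C\CCCCCCCCCCC[C@@H](Oc1cc(OCOC)ccc1OCOC)CC(=O)O
F3 | step 7 | (3R,15Z)-3-[2,5-bis(methoxymethoxy)phenoxy]icos-15-enoic trifluoroacetic anhydride | CCCC/C=C\CCCCCCCCCCC[C@@H](Oc1cc(OCOC)ccc1OCOC)CC(=O)OC(=O)C(F)(F)F
F0 | step 5 | none | none
F4 | step 2 | 2-bromo-3,6-bis(methoxymethoxy)benzaldehyde | O=Cc1c(Br)c(OCOC)ccc1OCOC
F5 | step 2 | 2-bromo-3,6-bis(methoxymethoxy)phenyl formate | O=COc1c(Br)c(OCOC)ccc1OCOC
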